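**Plan**

- Retrosynthesis cuts, in this order: both pyridylmethyl–chain C–C bonds at the two termini; N1–C1' of the N-chain; C6–C6a of the cyclopentane; O2–C3 and then C3–C3a of a monocyclic 2-isoxazoline precursor.
- Forward: C3–C3a is joined by an asymmetric Michael addition; the 1,2-oxazole ring (O2–N1=C6a–C3a–C3) is closed next; the carbocycle is closed onto it; the N-chain and finally both pyridines are added.
- Enabling feature: C6a is the imine carbon of a 3-unsubstituted 2-isoxazoline, a cyclic oxime ether O2–N1=C6a. It is a radical acceptor lying three carbons from C6 on the arm at C3a, and the five-membered N–O ring allows only cis ring fusion.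
- Stereochemistry: C3 and C3a come from one amine-catalysed Michael addition, relayed by Baeyer–Villiger oxidation (retention) and SN2 ring closure (inversion) to the cis-4,5-disubstituted isoxazoline; C6a comes from the ring closure itself; the Z-alkene comes from a Wittig reaction.

Key step: step 8

Assumption: the enamine Michael addition of step 3 is taken to follow the same facial course with the β-alkyl nitroalkene 5 as with β-aryl nitroalkenes, so that the (S)-configured catalyst leads to (2R,3R)-8.

**Step 1**
Reactants: 1 4-[(tert-butyldimethylsilyl)oxy]butanal; 2 nitromethane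
Product: 5 (E)-tert-butyldimethyl[(5-nitropent-4-en-1-yl)oxy]silane, via nitro alcohol 3 (not isolated), via nitro mesylate 4 (not isolated)
Conditions: MeNO2 (5 equiv), KOt-Bu (10 mol %), THF/t-BuOH, 0 °C; then MsCl, Et3N, CH2Cl2, 0 °C
Reagents that add atoms: methanesulfonyl chloride, CS(=O)(=O)Cl (its atoms stay only in intermediate 4)
Why: Henry addition followed by E1cB elimination of the derived mesylate should give the conjugated (E)-nitroalkene, the thermodynamic geometry; the silyl ether is inert to both stages.

**Step 2**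
Reactants: 6 9-chlorononan-1-ol
Product: 7 9-chlorononanal
Conditions: TEMPO (10 mol %), PhI(OAc)2, CH2Cl2, rt
Reagents that add atoms: none
Why: TEMPO/PhI(OAc)2 oxidation of a primary alcohol stops at the aldehyde and leaves the alkyl chloride untouched.

**Step 3**
Reactants: 7 9-chlorononanal; 5 (E)-tert-butyldimethyl[(5-nitropent-4-en-1-yl)oxy]silane
Product: 8 (2R)-2-[(2R)-5-[(tert-butyldimethylsilyl)oxy]-1-nitropentan-2-yl]-9-chlorononanal
Conditions: (S)-α,α-diphenylprolinol trimethylsilyl ether (10 mol %), 4-nitrophenol (10 mol %), toluene, rt; 7 in 1.5-fold excess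
Reagents that add atoms: none
Why: Enamine-catalysed Michael addition of an aldehyde to a nitroalkene: the (E)-enamine of 7, shielded on one face by the diphenyl(silyloxy)methyl group, should add to 5 through a synclinal open transition state to give the syn adduct, setting C3 and C3a of the target in one event.

**Step 4**
Reactants: 8 (2R)-2-[(2R)-5-[(tert-butyldimethylsilyl)oxy]-1-nitropentan-2-yl]-9-chlorononanal
Product: 10 (4S,5R)-1-[(tert-butyldimethylsilyl)oxy]-12-chloro-4-(nitromethyl)dodecan-5-ol, via formate 9 (not isolated)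
Conditions: mCPBA, Na2HPO4, CH2Cl2, 0 °C → rt; then K2CO3 (cat.), MeOH, 0 °C
Reagents that add atoms: 3-chloroperbenzoic acid, OOC(=O)c1cccc(Cl)c1 (one oxygen atom)
Why: Baeyer–Villiger oxidation of an α-branched aldehyde: the secondary alkyl group should migrate to oxygen in preference to hydride and with retention of configuration, and catalytic K2CO3 in MeOH cleaves the formate without touching the silyl ether, the chloride or the stereocentres.

**Step 5**
Reactants: 10 (4S,5R)-1-[(tert-butyldimethylsilyl)oxy]-12-chloro-4-(nitromethyl)dodecan-5-ol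
Product: 12 (4S,5S)-4-{3-[(tert-butyldimethylsilyl)oxy]propyl}-5-(7-chloroheptyl)-4,5-dihydro-1,2-oxazole 2-oxide, via mesylate 11 (not isolated)
Conditions: MsCl, Et3N, CH2Cl2, 0 °C; then DBU, MeCN, rt
Reagents that add atoms: methanesulfonyl chloride, CS(=O)(=O)Cl (its atoms stay only in intermediate 11)
Why: Mesylation, then intramolecular O-alkylation of the DBU-generated nitronate (5-exo-tet SN2, the established route from γ-sulfonyloxy nitroalkanes to 2-isoxazoline 2-oxides): inversion at the carbinol carbon should place the chloroheptyl chain cis to the silyloxypropyl arm.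

**Step 6**
Reactants: 12 (4S,5S)-4-{3-[(tert-butyldimethylsilyl)oxy]propyl}-5-(7-chloroheptyl)-4,5-dihydro-1,2-oxazole 2-oxide
Product: 13 (4S,5S)-4-{3-[(tert-butyldimethylsilyl)oxy]propyl}-5-(7-chloroheptyl)-4,5-dihydro-1,2-oxazole
Conditions: P(OMe)3, toluene, 100 °C
Reagents that add atoms: none
Why: Trialkyl phosphites remove the exocyclic oxygen of cyclic nitronates (oxygen transfer to trivalent phosphorus) to give the 2-isoxazoline; C4 and C5 are not involved, and the primary chloride is too unreactive for an Arbuzov reaction at this temperature.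

**Step 7**
Reactants: 13 (4S,5S)-4-{3-[(tert-butyldimethylsilyl)oxy]propyl}-5-(7-chloroheptyl)-4,5-dihydro-1,2-oxazole
Product: 14 (4S,5S)-4-(3-bromopropyl)-5-(7-chloroheptyl)-4,5-dihydro-1,2-oxazole
Conditions: Ph3PBr2, CH2Cl2, 0 °C → rt
Reagents that add atoms: dibromotriphenylphosphorane, BrP(Br)(c1ccccc1)(c1ccccc1)c1ccccc1 (one bromine atom)
Why: Ph3PBr2 converts primary tert-butyldimethylsilyl ethers directly into bromides (oxyphosphonium formation, then SN2 by bromide) under non-basic conditions that spare the base-labile 3-unsubstituted isoxazoline.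

**Step 8**
Reactants: 14 (4S,5S)-4-(3-bromopropyl)-5-(7-chloroheptyl)-4,5-dihydro-1,2-oxazole
Product: 15 (3S,3aS,6aR)-3-(7-chloroheptyl)hexahydro-1H-cyclopenta[c][1,2]oxazole
Conditions: Bu3SnH (1.2 equiv), AIBN (10 mol %), benzene (0.01 M), 80 °C, syringe-pump addition; aq. KF work-up
Reagents that add atoms: none
Why: Proposed new method: Bu3Sn• abstracts bromine from the primary C–Br bond of 14 (the C–Cl bond reacts far more slowly), and the nucleophilic primary radical at C6 should add to the imine carbon C6a of the 2-isoxazoline, giving an oxygen-stabilised N-centred alkoxyaminyl radical that takes hydrogen from Bu3SnH and carries the chain. The closest known reaction type is the stannane-mediated 5-exo cyclization of alkyl radicals onto acyclic aldoxime O-alkyl ethers; here the oxime ether is held in a ring. The cyclopentane is closed in the 5-exo-trig mode (attack at carbon, nitrogen outside the new ring), which should be preferred over 6-endo attack at nitrogen both by ring size and by polarity. The new stereocentre C6a is fixed by the three-carbon arm on C3a, which can reach C6a only from its own face, so only the cis-fused bicyclo[3.3.0] skeleton can form and H6a ends syn to H3a and H3, that is (6aR) with the chloroheptyl chain on the concave face. The step needs cyclization to outrun direct reduction of the radical and 1,5-hydrogen transfer from C3–H. The low stannane concentration and the fast addition expected at an unsubstituted aldoxime-type carbon should secure this.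

**Step 9**
Reactants: 16 8-chlorooctan-1-ol
Product: 17 8-chlorooctanal
Conditions: TEMPO (10 mol %), PhI(OAc)2, CH2Cl2, rt
Reagents that add atoms: none
Why: Same selective alcohol-to-aldehyde oxidation as in step 2.

**Step 10**
Reactants: 18 (3-cyanopropyl)triphenylphosphonium bromide; 17 8-chlorooctanal
Product: 20 (4Z)-12-chlorododec-4-enenitrile, via ylide 19 (not isolated)
Conditions: NaN(SiMe3)2, THF, −78 → 0 °C; then 17, −78 °C → rt
Reagents that add atoms: none
Why: Wittig reaction of a non-stabilised ylide under lithium-free conditions at low temperature should give the (Z)-alkene through the kinetically favoured cis-oxaphosphetane; nitrile and chloride are inert.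

**Step 11**
Reactants: 20 (4Z)-12-chlorododec-4-enenitrile
Product: 22 (4Z)-12-chlorododec-4-enal, via aluminium imine 21 (not isolated)
Conditions: i-Bu2AlH, CH2Cl2, −78 °C; then aq. HCl, 0 °C
Reagents that add atoms: water, O (carbonyl oxygen); diisobutylaluminium hydride, CC(C)C[AlH]CC(C)C (aluminium stays only in intermediate 21)
Why: i-Bu2AlH adds once to the nitrile at −78 °C to give the aluminium imine, which is hydrolysed to the aldehyde on acidic work-up; the remote (γ,δ) Z-alkene cannot move into conjugation under these conditions.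

**Step 12**
Reactants: 15 (3S,3aS,6aR)-3-(7-chloroheptyl)hexahydro-1H-cyclopenta[c][1,2]oxazole; 22 (4Z)-12-chlorododec-4-enal
Product: 24 (3S,3aS,6aR)-3-(7-chloroheptyl)-1-[(4Z)-12-chlorododec-4-en-1-yl]hexahydro-1H-cyclopenta[c][1,2]oxazole, via iminium acetate 23 (not isolated)
Conditions: NaBH(OAc)3, AcOH, ClCH2CH2Cl, rt
Reagents that add atoms: acetic acid, CC(=O)O (acetate counter-ion of intermediate 23 only)
Why: Reductive amination: the N–H isoxazolidine, an alkoxyamine made nucleophilic by the alpha effect, condenses with the aldehyde to an N-alkoxyiminium ion that NaBH(OAc)3 reduces; no stereocentre is touched and both chlorides survive.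

**Step 13**
Reactants: 24 (3S,3aS,6aR)-3-(7-chloroheptyl)-1-[(4Z)-12-chlorododec-4-en-1-yl]hexahydro-1H-cyclopenta[c][1,2]oxazole
Product: 25 (3S,3aS,6aR)-3-(7-iodoheptyl)-1-[(4Z)-12-iodododec-4-en-1-yl]hexahydro-1H-cyclopenta[c][1,2]oxazole
Conditions: NaI (6 equiv), 2-butanone, 80 °C
Reagents that add atoms: sodium iodide, [Na+].[I-]
Why: Finkelstein exchange (SN2) at both primary chlorides, driven by precipitation of NaCl, should give the more reactive di-iodide.

**Step 14**
Reactants: 26 3-methylpyridine; 25 (3S,3aS,6aR)-3-(7-iodoheptyl)-1-[(4Z)-12-iodododec-4-en-1-yl]hexahydro-1H-cyclopenta[c][1,2]oxazole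
Product: 28 target, via lithiated picoline 27 (not isolated)
Conditions: LiN(i-Pr)2 (5 equiv), 26 (6 equiv), THF/DMPU, −78 °C; then 25, −78 °C → rt
Reagents that add atoms: lithium diisopropylamide, [Li+].CC(C)[N-]C(C)C (lithium stays only in intermediate 27)
Why: Lateral lithiation of 3-methylpyridine gives the picolyl anion, whose two-fold SN2 alkylation by the primary iodides should install both 3-pyridyl termini with the required one-carbon extension; the isoxazolidine and the Z-alkene carry no acidic or electrophilic site.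

**Compound list**

1 | 4-[(tert-butyldimethylsilyl)oxy]butanal | O=CCCCO[Si](C)(C)C(C)(C)C | starting material
2 | nitromethane | C[N+](=O)[O-] | starting material
3 | 5-[(tert-butyldimethylsilyl)oxy]-1-nitropentan-2-ol (racemic) | OC(C[N+](=O)[O-])CCCO[Si](C)(C)C(C)(C)C | intermediate
4 | 5-[(tert-butyldimethylsilyl)oxy]-1-nitropentan-2-yl methanesulfonate (racemic) | CS(=O)(=O)OC(C[N+](=O)[O-])CCCO[Si](C)(C)C(C)(C)C | intermediate
5 | (E)-tert-butyldimethyl[(5-nitropent-4-en-1-yl)oxy]silane | O=[N+]([O-])/C=C/CCCO[Si](C)(C)C(C)(C)C | intermediate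
6 | 9-chlorononan-1-ol | OCCCCCCCCCCl | starting material
7 | 9-chlorononanal | O=CCCCCCCCCCl | intermediate
8 | (2R)-2-[(2R)-5-[(tert-butyldimethylsilyl)oxy]-1-nitropentan-2-yl]-9-chlorononanal | O=C[C@H](CCCCCCCCl)[C@H](C[N+](=O)[O-])CCCO[Si](C)(C)C(C)(C)C | intermediate
9 | (4S,5R)-1-[(tert-butyldimethylsilyl)oxy]-12-chloro-4-(nitromethyl)dodecan-5-yl formate | O=CO[C@H](CCCCCCCCl)[C@H](C[N+](=O)[O-])CCCO[Si](C)(C)C(C)(C)C | intermediate
10 | (4S,5R)-1-[(tert-butyldimethylsilyl)oxy]-12-chloro-4-(nitromethyl)dodecan-5-ol | O[C@H](CCCCCCCCl)[C@H](C[N+](=O)[O-])CCCO[Si](C)(C)C(C)(C)C | intermediate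
11 | (4S,5R)-1-[(tert-butyldimethylsilyl)oxy]-12-chloro-4-(nitromethyl)dodecan-5-yl methanesulfonate | CS(=O)(=O)O[C@H](CCCCCCCCl)[C@H](C[N+](=O)[O-])CCCO[Si](C)(C)C(C)(C)C | intermediate
12 | (4S,5S)-4-{3-[(tert-butyldimethylsilyl)oxy]propyl}-5-(7-chloroheptyl)-4,5-dihydro-1,2-oxazole 2-oxide (substituents cis) | ClCCCCCCC[C@@H]1O[N+]([O-])=C[C@@H]1CCCO[Si](C)(C)C(C)(C)C | intermediate
13 | (4S,5S)-4-{3-[(tert-butyldimethylsilyl)oxy]propyl}-5-(7-chloroheptyl)-4,5-dihydro-1,2-oxazole (substituents cis) | ClCCCCCCC[C@@H]1ON=C[C@@H]1CCCO[Si](C)(C)C(C)(C)C | intermediate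
14 | (4S,5S)-4-(3-bromopropyl)-5-(7-chloroheptyl)-4,5-dihydro-1,2-oxazole (substituents cis) | ClCCCCCCC[C@@H]1ON=C[C@@H]1CCCBr | intermediate
15 | (3S,3aS,6aR)-3-(7-chloroheptyl)hexahydro-1H-cyclopenta[c][1,2]oxazole (cis-fused, chain on the concave face) | N1O[C@@H](CCCCCCCCl)[C@H]2CCC[C@H]21 | intermediate
16 | 8-chlorooctan-1-ol | OCCCCCCCCCl | starting material
17 | 8-chlorooctanal | O=CCCCCCCCCl | intermediate
18 | (3-cyanopropyl)triphenylphosphonium bromide | N#CCCC[P+](c1ccccc1)(c1ccccc1)c1ccccc1.[Br-] | starting material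
19 | (3-cyanopropylidene)triphenylphosphorane | N#CCCC=P(c1ccccc1)(c1ccccc1)c1ccccc1 | intermediate
20 | (4Z)-12-chlorododec-4-enenitrile | N#CCC/C=C\CCCCCCCCl | intermediate
21 | (4Z)-12-chloro-N-(diisobutylalumanyl)dodec-4-en-1-imine | ClCCCCCCC/C=C\CCC=N[Al](CC(C)C)CC(C)C | intermediate
22 | (4Z)-12-chlorododec-4-enal | O=CCC/C=C\CCCCCCCCl | intermediate
23 | (3S,3aS,6aR)-3-(7-chloroheptyl)-1-[(4Z)-12-chlorododec-4-en-1-ylidene]hexahydro-1H-cyclopenta[c][1,2]oxazol-1-ium acetate | ClCCCCCCC/C=C\CCC=[N+]1O[C@@H](CCCCCCCCl)[C@H]2CCC[C@H]21.CC(=O)[O-] | intermediate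
24 | (3S,3aS,6aR)-3-(7-chloroheptyl)-1-[(4Z)-12-chlorododec-4-en-1-yl]hexahydro-1H-cyclopenta[c][1,2]oxazole | ClCCCCCCC/C=C\CCCN1O[C@@H](CCCCCCCCl)[C@H]2CCC[C@H]21 | intermediate
25 | (3S,3aS,6aR)-3-(7-iodoheptyl)-1-[(4Z)-12-iodododec-4-en-1-yl]hexahydro-1H-cyclopenta[c][1,2]oxazole | ICCCCCCC/C=C\CCCN1O[C@@H](CCCCCCCI)[C@H]2CCC[C@H]21 | intermediate
26 | 3-methylpyridine | Cc1cccnc1 | starting material
27 | (pyridin-3-ylmethyl)lithium | [Li]Cc1cccnc1 | intermediate
28 | (3S,3aS,6aR)-3-[8-(pyridin-3-yl)octyl]-1-[(4Z)-13-(pyridin-3-yl)tridec-4-en-1-yl]hexahydro-1H-cyclopenta[c][1,2]oxazole | C(=C/CCCN1O[C@@H](CCCCCCCCc2cccnc2)[C@H]2CCC[C@H]21)/CCCCCCCCc1cccnc1 | target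

**Totals**

Total step count: 14. Longest linear sequence: 10 steps (steps 1, 3, 4, 5, 6, 7, 8, 12, 13, 14).

**Steps most likely to fail**

1. Step 8 (bears the label). Addition of the primary radical to the ring C=N may be too slow relative to hydrogen transfer from the stannane, so that the C–Br bond is simply reduced, or the alkoxyaminyl radical may fail to propagate the chain. The fallback uses known chemistry, sets out from 22 and rejoins the route at 15. A Wittig reaction of 22 with Ph3P=CHOMe would give the enol ether (5Z)-13-chloro-1-methoxytrideca-1,5-diene F1, and mild aqueous acid the homologous aldehyde (5Z)-13-chlorotridec-5-enal F2. Condensation of F2 with 2,3:5,6-di-O-isopropylidene-D-mannose oxime F3 (from commercial diacetone-D-mannose and NH2OH) would give the N-glycosyl nitrone N-(2,3:5,6-di-O-isopropylidene-α-D-mannofuranosyl)-(5Z)-13-chlorotridec-5-en-1-imine N-oxide F4, not isolated. On heating in toluene this should close both rings by the long-established intramolecular nitrone–alkene cycloaddition. The Z-alkene places the chloroheptyl chain cis to the carbocycle and the sugar differentiates the two faces, so that (3S,3aS,6aR)-3-(7-chloroheptyl)-1-(2,3:5,6-di-O-isopropylidene-α-D-mannofuranosyl)hexahydro-1H-cyclopenta[c][1,2]oxazole F5 can be separated from its diastereomer by chromatography. Acidic hydrolysis of the N-glycoside (dilute HCl, aqueous MeOH) would then give 15.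

2. Step 5. E2 loss of the hindered secondary mesylate, or C-alkylation of the nitronate to a three-membered ring, may compete with the O-alkylation. The fallback sets out from 10 and rejoins the route at 13, bypassing 11, 12 and step 6. The primary nitro group of 10 would be reduced to the aldoxime (2S)-5-[(tert-butyldimethylsilyl)oxy]-2-[(1R)-8-chloro-1-hydroxyoctyl]pentanal oxime F6 with SnCl2, PhSH and Et3N. An intramolecular Mitsunobu reaction (PPh3, DIAD, THF) would then let the oxime oxygen, after E/Z equilibration, displace the activated secondary hydroxyl with inversion and give 13 directly.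

3. Step 14. The two-fold alkylation may stop half-way, the primary iodides may undergo base-induced elimination, and the lithiated picoline may add to further picoline. The fallback sets out from 25 and ends at 28. It replaces the hard carbanion by a nickel-catalysed sp3–sp3 Negishi coupling: (pyridin-3-ylmethyl)zinc chloride F7, made from 3-(chloromethyl)pyridine with Zn and LiCl, would be coupled with both primary iodides of 25 using Ni(acac)2 and 4-fluorostyrene in THF/N-methylpyrrolidone.

**Further compounds**

F1 | step 8 | (5Z)-13-chloro-1-methoxytrideca-1,5-diene (enol ether, E/Z mixture at C1) | COC=CCC/C=C\CCCCCCCCl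
F2 | step 8 | (5Z)-13-chlorotridec-5-enal | O=CCCC/C=C\CCCCCCCCl
F3 | step 8 | 2,3:5,6-di-O-isopropylidene-D-mannose oxime | ON=C[C@H]1OC(C)(C)O[C@H]1[C@H](O)[C@H]1COC(C)(C)O1
F4 | step 8 | N-(2,3:5,6-di-O-isopropylidene-α-D-mannofuranosyl)-(5Z)-13-chlorotridec-5-en-1-imine N-oxide | [O-][N+](=CCCC/C=C\CCCCCCCCl)[C@H]1O[C@H]([C@H]2COC(C)(C)O2)[C@@H]2OC(C)(C)O[C@H]12
F5 | step 8 | (3S,3aS,6aR)-3-(7-chloroheptyl)-1-(2,3:5,6-di-O-isopropylidene-α-D-mannofuranosyl)hexahydro-1H-cyclopenta[c][1,2]oxazole | N1([C@H]3O[C@H]([C@H]4COC(C)(C)O4)[C@@H]4OC(C)(C)O[C@H]34)O[C@@H](CCCCCCCCl)[C@H]2CCC[C@H]21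
F6 | step 5 | (2S)-5-[(tert-butyldimethylsilyl)oxy]-2-[(1R)-8-chloro-1-hydroxyoctyl]pentanal oxime | ON=C[C@H](CCCO[Si](C)(C)C(C)(C)C)[C@H](O)CCCCCCCCl
F7 | step 14 | (pyridin-3-ylmethyl)zinc chloride | Cl[Zn]Cc1cccnc1
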